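(The numbers in the tables were computed on assumed constants; noise was put on by code.)

In a one-step world, free catalyst would carry left-handed substrate through catalyst intermediate A to left-handed product, and the excess would stand at 100 %. The opposite pole is a catalyst blind to handedness: equal products and an excess of zero, the zero of our scale.

| flask | left-handed substrate | right-handed substrate | reagent | free catalyst | temperature | remark | time |
|---|---|---|---|---|---|---|---|
| midnight | 0.016 M | 0.016 M | 0.032 M | 0.11 mM | 15 °C | run made earlier |  |
| winter | 0.016 M | 0.016 M | 0.032 M | 0.24 mM | 42 °C | run made earlier |  |
| spring | 0.024 M | 0.024 M | 0.032 M | 0.16 mM | 15 °C | run made earlier |  |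
| Saturday's | 0.016 M | 0.016 M | 0.0320 M | 0.16 mM | 35 °C |  | 2.0 d |
| Sunday's | 0.016 M | 0.016 M | 0.0320 M | 0.16 mM | 50 °C |  | 2.0 d |
| Wednesday's | 0.016 M | 0.016 M | 0.0320 M | 0.16 mM | 20 °C |  | 2.0 d |
| Tuesday's | 0.016 M | 0.016 M | 0.0320 M | 0.16 mM | 65 °C |  | 2.0 d |

midnight run (percent of the left-handed substrate and right-handed substrate together charged)

| time / d | left-handed product / % | right-handed product / % | left-handed substrate / % |
|---|---|---|---|
| 0.625 | 2 | 2 | 47 |
| 1.67 | 9 | 1 | 45 |
| 3.00 | 13 | 2 | 36 |
| 5.00 | 19 | 2 | 29 |

winter run (percent of the left-handed substrate and right-handed substrate together charged)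

| time / h | left-handed product / % | right-handed product / % | left-handed substrate / % |
|---|---|---|---|
| 3.00 | 11 | 1 | 35 |
| 8.00 | 26 | 3 | 21 |
| 15.0 | 44 | 4 | 7 |
| 40.0 | 49 | 19 | 0 |

spring run (percent of the left-handed substrate and right-handed substrate together charged)

| time / d | left-handed product / % | right-handed product / % | left-handed substrate / % |
|---|---|---|---|
| 0.333 | 1 | 0 | 50 |
| 0.833 | 4 | 2 | 47 |
| 1.67 | 8 | 0 | 42 |
| 5.00 | 19 | 0 | 32 |

(standard deviation of a reading: 1.5 percentage points)

- free catalyst is single-handed; left-handed substrate and right-handed substrate are mirror images of each other, charged as a racemate, each of them at the stated concentration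
- candidate steps: free catalyst + left-handed substrate <-> catalyst intermediate A; free catalyst + right-handed substrate <-> catalyst intermediate B; reagent + catalyst intermediate A -> free catalyst + left-handed product; reagent + catalyst intermediate B -> free catalyst + right-handed product; 2 free catalyst <-> resting dimer; free catalyst -> spent catalyst
- an excess is the difference of the two amounts in percent of their sum
- an excess is below zero if the other one leads

1. the best flask by excess of left-handed product over right-handed product; "all alike" if 1.5 percentage points covers them all (Saturday's / Sunday's / Wednesday's / Tuesday's / all alike)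
2. excess of left-handed product over right-handed product at the end, Saturday's
3. excess of left-handed product over right-handed product at the end, Sunday's
4. excess of left-handed product over right-handed product at the end, Wednesday's
5. excess of left-handed product over right-handed product at the end, Tuesday's

Now we add the second process, right-handed substrate going through catalyst intermediate B to right-handed product. The winter run at 15.0 h reads 44 % of left-handed product and 4 % of right-handed product, an excess of 83.3 %. This is a reading, with a scatter of 1.5 percentage points on each product.

The third addition is that left-handed substrate is finite. Each substrate is charged equally, so left-handed product can reach a ceiling, the left-hand share of the charge, of 50.0 %. Once it stands there, the excess is the ceiling minus right-handed product, over the ceiling plus right-handed product, and it reaches zero when right-handed product reaches the same ceiling. The winter run at 40.0 h reads 49 % and 19 %, and the ceiling rule gives 44.9 %. The resting dimer and spent catalyst come last: they take catalyst out of its round and can alter the pace, but they do not enter this rule.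

Our own reckoning is for Wednesday's. The midnight run had 19 % of left-handed product at 5.00 d. Counting product per catalyst and per time, Wednesday's would need 4.52 times the midnight pace to reach the ceiling, with its temperature at 20 °C against 15 °C. The winter run at 42 °C reads 8.49 times that pace. So we expect Wednesday's to stay below the ceiling, and we take the winter reading of 83.3 % as its excess, although that reading comes from another temperature.

The forecast is a little higher for that flask, at 85 % (75 % to 94 %), and names Wednesday's best. It gives Saturday's 72 % (55 % to 84 %), Sunday's 35 % (15 % to 60 %) and Tuesday's 12 % (0 % to 45 %). Its ground: “The ee is therefore set by how far each flask runs past exhaustion of the left substrate.”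

The flasks give 86.6 % in Wednesday's, 70.7 % in Saturday's, 32.5 % in Sunday's and 13.3 % in Tuesday's.

    free catalyst + left-handed substrate ⇌ catalyst intermediate A (K = 960 /M, k = 66000 /M/h, Ea = 44.0 kJ/mol, ΔH = −42.0 kJ/mol)
    free catalyst + right-handed substrate ⇌ catalyst intermediate B (K = 170 /M, k = 2.80 × 10⁵ /M/h, Ea = 40.0 kJ/mol, ΔH = −14.0 kJ/mol)
    reagent + catalyst intermediate A → free catalyst + left-handed product (k = 460 /M/h, Ea = 70.0 kJ/mol)
    reagent + catalyst intermediate B → free catalyst + right-handed product (k = 180 /M/h, Ea = 55.0 kJ/mol)
    2 free catalyst ⇌ resting dimer (K = 2200 /M, k = 3100 /M/h, Ea = 56.0 kJ/mol, ΔH = −28.0 kJ/mol)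
    free catalyst → spent catalyst (k = 1.10 × 10⁻⁴ /h, Ea = 115 kJ/mol)
    (constants at 50 °C)

In Tuesday's, the step from free catalyst and left-handed substrate to catalyst intermediate A has 98 % of its turnover up to 2.0 d behind it at 0.400 d, earlier than the reading. At 2.00 d left-handed product stands at 50.0 % and right-handed product at 38.3 %, which under the ceiling of 50.0 % makes an excess of 13.3 %. The same flask left until 8.0 d holds 47.2 % of right-handed product, which under that ceiling makes an excess of 2.84 %.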